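Late in the larch run, at 6.00 d, the complex X is down to 26.6% and E, which has two ligands exchanged, to 3.8%, so 73.4% of X has gone.

| setting | larch | flask |
|---|---|---|
| X | 0.13 M | 0.13 M |
| D | 0.50 equiv | 0.500 equiv |
| J | 0.50 equiv | 0.500 equiv |
| G | 0.039 M | 0.0390 M |
| remark | the very flask that is asked about, followed so far |  |
| time |  | 15 d |

larch run (percent of the X charged)

| time / d | X / % | E / % |
|---|---|---|
| 0.500 | 41.4 | 3.3 |
| 1.04 | 34.0 | 5.4 |
| 2.50 | 28.7 | 5.4 |
| 6.00 | 26.6 | 3.8 |

(readings scatter by 0.3 percentage points)

1. which holds at 15 d: what has brought the reaction to rest, or that it has not come to rest (D has run out first / it is still moving / forward and back rates have come level / all of X has reacted)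
2. part of the X gone at 15 d
3. the E standing at 15 d, as a percentage of the X charged
4. the Z standing at 15 d, as a percentage of the X charged

- what was read earlier has a scatter of 0.3 percentage points, one standard deviation
- a reading or a percentage of E counts all its forms, free or not
- the reaction counts as stopped when no species that holds the X changes by six tenths of a point or more over the second half of the time

Z, with one ligand exchanged, is never read, so I bracket it by counting turnovers. Each Z has taken one D and each E two. I take D as the donor, so the exchange count N = Z + 2E cannot pass the D charged, 50.0% of X, my exchange ceiling, a stoichiometric limit. The X lost stands above that ceiling, and the excess of 23 percentage points is less than the G charged, 30.0% of X. I therefore read G as a taker of at most one X each, and as no donor.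

From above, at 6.00 d:

Z ≤ 50.0% − 2 × 3.8% = 42.4%

From below, at 6.00 d:

Z ≥ 100% − 30.0% − 26.6% − 3.8% = 39.6%

If X and E slip further, both edges rise; I commit to Z near 41.0%.

The forecast says it is still moving, with X gone 75.5%, E 2% and Z 73.5%, holding that G “looks like a second donor of the exchanged ligand”. Its Z stands above my upper edge.

    X + D ⇌ J + Z (K = 61.0, k = 0.0180 M⁻¹ min⁻¹)
    Z + D ⇌ J + E (K = 2.80, k = 0.00920 M⁻¹ min⁻¹)
    G + X → L (k = 0.240 M⁻¹ min⁻¹)
    Q ⇌ E, rate k4*(cs4 - [E]) while solid is left; crystals form when [E] > cs4 (solubility = 45.0 mM, k = 0.0120 min⁻¹)

At 15 d the flask stands thus: forward and back rates have come level, with X gone 74.4%, E 3.07%, and Z 41.3%, inside my bracket. G + X → L ran while G was there, with half its turnover done by 0.412 h, leaving L at 30.0% and G at 0%; X + D ran on, with 95% of its turnover behind it at 3.00 d, and at 15 d N stands at 47.4%, under the ceiling of 50.0%. In the neighbour flask with 0.098 M of G, N stands at 32.3%, below the same ceiling of 50.0%, with 35% of the charged D still there and L at 75.4%.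

(The earlier runs and the new flask are simulated with constants of no real substance, and the scatter is random.)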